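**Plan** (tetralone numbering: C1 ketone, C4 stereocentre; naphthyl atoms primed)
- Cuts, in retrosynthetic order: the three phenolic O–H (as benzyl ethers), C1–C8a (Friedel–Crafts acylation), C3–C4 together with a temporary O5–C1 ester bond ([4+3] annulation), and C4–C4a (aryllithium plus aldehyde).
- Enabling feature: the C5 hydroxyl is ortho to C4a, the ring carbon that carries C4. O5–C5–C4a–C4 is therefore a latent ortho-quinone methide with C4 as its electrophilic end. O5 is an internal nucleophile on which the future ketone carbon C1 can be parked as a seven-membered aryl lactone.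
- Forward: both aromatic units are bought. Symmetric 1,5-dimethoxynaphthalene is formylated and only the methoxy group para to CHO is exchanged for benzyloxy. The aldehyde is joined to dilithiated 4-(benzyloxy)-2-bromophenol, and the carbinol becomes the sulfone.
- Rings: the oxepinone closes in step 7 and is opened in step 8. The cyclohexanone ring of the tetralone closes in step 9 at C8a, the only free position ortho to C4a.
- Stereochemistry: C4 (S) is set in step 7 by the chiral triazolium carbene alone, and no later step touches C4–H.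

Key step: step 7

Assumption: the sense of induction of the aminoindanol triazolium catalyst with a β-unsubstituted homoenolate cannot be predicted with confidence. The (5aS,10bR) salt is written, and its equally available (5aR,10bS) antipode takes its place if the configuration of 13 proves to be R.

**Step 1**
Reactants: 1 1,5-dimethoxynaphthalene
Product: 3 4,8-dimethoxynaphthalene-1-carbaldehyde, via [(4,8-dimethoxynaphthalen-1-yl)methylidene]dimethylammonium chloride 2 (not isolated)
Conditions: POCl3, DMF, toluene, 0 → 100 °C; then ice–water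
Reagents that add atoms: N,N-dimethylformamide CN(C)C=O; water O
Why: Vilsmeier–Haack formylation attacks para to a methoxy group, and because C4 and C8 of the symmetric diether 1 are equivalent and the first formyl group deactivates the system, a single mono-aldehyde should result after hydrolysis of iminium salt 2.

**Step 2**
Reactants: 3 4,8-dimethoxynaphthalene-1-carbaldehyde
Product: 4 4-hydroxy-8-methoxynaphthalene-1-carbaldehyde
Conditions: NaSEt (1.5 equiv), DMF, 100 °C; then 1 M HCl
Reagents that add atoms: none
Why: Nucleophilic (SN2) aryl methyl ether cleavage by thiolate follows leaving-group ability, so the C4 methoxy group, whose aryloxide is conjugated with the para formyl group, should be cleaved in preference to the non-conjugated peri C8 methoxy group, and the anionic product resists a second cleavage.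

**Step 3**
Reactants: 4 4-hydroxy-8-methoxynaphthalene-1-carbaldehyde
Product: 5 4-(benzyloxy)-8-methoxynaphthalene-1-carbaldehyde
Conditions: BnBr, K2CO3, DMF, rt
Reagents that add atoms: benzyl bromide BrCc1ccccc1
Why: Williamson ether synthesis on the acidic naphthol proceeds under mild carbonate conditions that leave the aldehyde and the methyl ether untouched.

**Step 4**
Reactants: 6 4-(benzyloxy)phenol
Product: 7 4-(benzyloxy)-2-bromophenol
Conditions: NBS (1.0 equiv), CH2Cl2, 0 °C
Reagents that add atoms: N-bromosuccinimide O=C1CCC(=O)N1Br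
Why: Electrophilic aromatic bromination is directed by the stronger donor, the free hydroxyl, whose para position is blocked, so bromine should enter ortho to OH at the future C4a.

**Step 5**
Reactants: 7 4-(benzyloxy)-2-bromophenol; 5 4-(benzyloxy)-8-methoxynaphthalene-1-carbaldehyde
Product: 9 rac-4-(benzyloxy)-2-{[4-(benzyloxy)-8-methoxynaphthalen-1-yl](hydroxy)methyl}phenol, via lithium 4-(benzyloxy)-2-lithiophenolate 8 (not isolated)
Conditions: 7, n-BuLi (2.1 equiv), Et2O, 0 °C → rt; then 5 in THF, −78 → 0 °C; aq NH4Cl
Reagents that add atoms: none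
Why: Deprotonation and bromine–lithium exchange give the O,C-dilithiated phenol 8, a well-used unprotected ortho-hydroxyaryl anion, which undergoes 1,2-addition to the non-enolisable aldehyde 5 to form the C4–C4a bond, and the racemic carbinol centre is erased in step 7.

**Step 6**
Reactants: 9 rac-4-(benzyloxy)-2-{[4-(benzyloxy)-8-methoxynaphthalen-1-yl](hydroxy)methyl}phenol
Product: 10 rac-4-(benzyloxy)-2-{[4-(benzyloxy)-8-methoxynaphthalen-1-yl](4-methylbenzenesulfonyl)methyl}phenol
Conditions: p-TolSO2H (1.5 equiv), CH2Cl2, rt
Reagents that add atoms: p-toluenesulfinic acid Cc1ccc(cc1)S(=O)O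
Why: In this acid-promoted SN1-type substitution the sulfinic acid ionises the doubly activated benzhydrol and the soft sulfur of the sulfinate captures the cation, giving the standard storable ortho-quinone methide precursor as a racemate.

**Step 7**
Reactants: 10 rac-4-(benzyloxy)-2-{[4-(benzyloxy)-8-methoxynaphthalen-1-yl](4-methylbenzenesulfonyl)methyl}phenol; 11 acrolein
Product: 13 (S)-7-(benzyloxy)-5-[4-(benzyloxy)-8-methoxynaphthalen-1-yl]-4,5-dihydro-1-benzoxepin-2(3H)-one, via (6E)-4-(benzyloxy)-6-{[4-(benzyloxy)-8-methoxynaphthalen-1-yl]methylidene}cyclohexa-2,4-dien-1-one 12 (not isolated)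
Conditions: (5aS,10bR)-2-mesityl-5a,10b-dihydro-4H,6H-indeno[2,1-b][1,2,4]triazolo[4,3-d][1,4]oxazin-2-ium tetrafluoroborate (20 mol %), Cs2CO3 (1.5 equiv), 4 Å MS, toluene, 0 °C → rt; freshly distilled 11 (3 equiv) by syringe pump
Reagents that add atoms: none
Why: Cs2CO3 deprotonates the phenol of 10 and expels p-toluenesulfinate (E1cB) to give methide 12, while the free carbene adds to the formyl group of 11 and forms the extended Breslow intermediate (homoenolate), whose unsubstituted β-carbon (future C3) adds 1,4 to the methide carbon (future C4); tautomerisation gives the acyl azolium, which the liberated phenoxide O5 acylates with release of the catalyst. The closest known reaction is the carbene-catalysed homoenolate formal [4+3] annulation of enals with aryl-substituted ortho-quinone methides to 4,5-dihydro-1-benzoxepin-2(3H)-ones, and base-triggered release of such methides from 2-[aryl(sulfonyl)methyl]phenols is standard; acrolein is the smallest enal and is dosed slowly because it polymerises and can trap the carbene by conjugate addition. The one ring that closes, the seven-membered lactone, closes by 7-exo-trig addition–elimination of the phenoxide at the acyl azolium carbonyl C1. The one new stereocentre, C4, is controlled by the catalyst alone: the indane wall and the N-mesityl group shield one face of the planar homoenolate, and the methide must approach with its oxygen near the azolium (the arrangement that also allows ring closure), so one methide face is presented, helped by the peri-methoxynaphthyl ring standing perpendicular to the methide plane so that each of its interconverting rotamers leaves only the face on the C2′–H side open. The step needs C–C bond formation at the β-carbon rather than β-protonation (which would lead through the azolium enolate to the six-membered [4+2] lactone) and 1,4- rather than 1,2-attack on 12; rearomatisation of the hydroquinone ring secures the latter, and a strongly electrophilic neutral methide formed under aprotic conditions with an insoluble carbonate base favours the former.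

**Step 8**
Reactants: 13 (S)-7-(benzyloxy)-5-[4-(benzyloxy)-8-methoxynaphthalen-1-yl]-4,5-dihydro-1-benzoxepin-2(3H)-one
Product: 15 (S)-4-[2,5-bis(benzyloxy)phenyl]-4-[4-(benzyloxy)-8-methoxynaphthalen-1-yl]butanoic acid, via dipotassium (S)-4-[5-(benzyloxy)-2-oxidophenyl]-4-[4-(benzyloxy)-8-methoxynaphthalen-1-yl]butanoate 14 (not isolated)
Conditions: KOH (excess), THF–EtOH–H2O, rt; then BnBr, 60 °C; then 1 M HCl
Reagents that add atoms: potassium hydroxide [K+].[OH-]; benzyl bromide BrCc1ccccc1
Why: Saponification of the activated aryl lactone to phenoxide–carboxylate 14 and Williamson benzylation in the same alkaline medium (any benzyl ester formed is re-saponified) cap O5 so that the acid cannot relactonise on activation, and C4–H is not acidic under these conditions, so the configuration is retained.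

**Step 9**
Reactants: 15 (S)-4-[2,5-bis(benzyloxy)phenyl]-4-[4-(benzyloxy)-8-methoxynaphthalen-1-yl]butanoic acid
Product: 17 (S)-5,8-bis(benzyloxy)-4-[4-(benzyloxy)-8-methoxynaphthalen-1-yl]-3,4-dihydronaphthalen-1(2H)-one, via (S)-4-[2,5-bis(benzyloxy)phenyl]-4-[4-(benzyloxy)-8-methoxynaphthalen-1-yl]butanoic trifluoroacetic anhydride 16 (not isolated)
Conditions: (CF3CO)2O (3 equiv), CH2Cl2, 0 °C → rt
Reagents that add atoms: none
Why: Intramolecular Friedel–Crafts acylation through mixed anhydride 16, the mild standard for 4-(2,5-dialkoxyphenyl)butanoic acids, should close the six-membered ketone ring at C8a, which is activated by the ortho C8 benzyloxy group, faster than at naphthalene C2′, which lies meta to its own benzyloxy group, while the weak acid spares the benzyl ethers and the C4 centre.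

**Step 10**
Reactants: 17 (S)-5,8-bis(benzyloxy)-4-[4-(benzyloxy)-8-methoxynaphthalen-1-yl]-3,4-dihydronaphthalen-1(2H)-one
Product: 18 (S)-5,8-dihydroxy-4-(4-hydroxy-8-methoxynaphthalen-1-yl)-3,4-dihydronaphthalen-1(2H)-one (CNP0584478.1)
Conditions: H2 (1 atm), 10% Pd/C, EtOAc–MeOH, rt; work-up under argon
Reagents that add atoms: none
Why: Catalytic hydrogenolysis cleaves the three aryl benzyl ethers under neutral conditions, while the methyl ether, the C4–aryl bonds and the aryl ketone (deactivated by the hydrogen bond from the freed C8 hydroxyl) should persist, so the S configuration from step 7 is carried into 18.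

**Compound list**
1 | 1,5-dimethoxynaphthalene | COc1cccc2c(OC)cccc12 | starting material
2 | [(4,8-dimethoxynaphthalen-1-yl)methylidene]dimethylammonium chloride | COc1cccc2c(OC)ccc(C=[N+](C)C)c12.[Cl-] | intermediate
3 | 4,8-dimethoxynaphthalene-1-carbaldehyde | COc1cccc2c(OC)ccc(C=O)c12 | intermediate
4 | 4-hydroxy-8-methoxynaphthalene-1-carbaldehyde | COc1cccc2c(O)ccc(C=O)c12 | intermediate
5 | 4-(benzyloxy)-8-methoxynaphthalene-1-carbaldehyde | COc1cccc2c(OCc3ccccc3)ccc(C=O)c12 | intermediate
6 | 4-(benzyloxy)phenol | Oc1ccc(OCc2ccccc2)cc1 | starting material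
7 | 4-(benzyloxy)-2-bromophenol | Oc1ccc(OCc2ccccc2)cc1Br | intermediate
8 | lithium 4-(benzyloxy)-2-lithiophenolate | [Li]Oc1ccc(OCc2ccccc2)cc1[Li] | intermediate
9 | rac-4-(benzyloxy)-2-{[4-(benzyloxy)-8-methoxynaphthalen-1-yl](hydroxy)methyl}phenol | COc1cccc2c(OCc3ccccc3)ccc(C(O)c3cc(OCc4ccccc4)ccc3O)c12 | intermediate
10 | rac-4-(benzyloxy)-2-{[4-(benzyloxy)-8-methoxynaphthalen-1-yl](4-methylbenzenesulfonyl)methyl}phenol | COc1cccc2c(OCc3ccccc3)ccc(C(c3cc(OCc4ccccc4)ccc3O)S(=O)(=O)c3ccc(C)cc3)c12 | intermediate
11 | acrolein | C=CC=O | starting material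
12 | (6E)-4-(benzyloxy)-6-{[4-(benzyloxy)-8-methoxynaphthalen-1-yl]methylidene}cyclohexa-2,4-dien-1-one | COc1cccc2c(OCc3ccccc3)ccc(/C=C3\C=C(OCc4ccccc4)C=CC3=O)c12 | intermediate
13 | (S)-7-(benzyloxy)-5-[4-(benzyloxy)-8-methoxynaphthalen-1-yl]-4,5-dihydro-1-benzoxepin-2(3H)-one | COc1cccc2c(OCc3ccccc3)ccc([C@@H]3CCC(=O)Oc4ccc(OCc5ccccc5)cc43)c12 | intermediate
14 | dipotassium (S)-4-[5-(benzyloxy)-2-oxidophenyl]-4-[4-(benzyloxy)-8-methoxynaphthalen-1-yl]butanoate | COc1cccc2c(OCc3ccccc3)ccc([C@H](CCC(=O)[O-])c3cc(OCc4ccccc4)ccc3[O-])c12.[K+].[K+] | intermediate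
15 | (S)-4-[2,5-bis(benzyloxy)phenyl]-4-[4-(benzyloxy)-8-methoxynaphthalen-1-yl]butanoic acid | COc1cccc2c(OCc3ccccc3)ccc([C@H](CCC(=O)O)c3cc(OCc4ccccc4)ccc3OCc3ccccc3)c12 | intermediate
16 | (S)-4-[2,5-bis(benzyloxy)phenyl]-4-[4-(benzyloxy)-8-methoxynaphthalen-1-yl]butanoic trifluoroacetic anhydride | COc1cccc2c(OCc3ccccc3)ccc([C@H](CCC(=O)OC(=O)C(F)(F)F)c3cc(OCc4ccccc4)ccc3OCc3ccccc3)c12 | intermediate
17 | (S)-5,8-bis(benzyloxy)-4-[4-(benzyloxy)-8-methoxynaphthalen-1-yl]-3,4-dihydronaphthalen-1(2H)-one | COc1cccc2c(OCc3ccccc3)ccc([C@@H]3CCC(=O)c4c(OCc5ccccc5)ccc(OCc5ccccc5)c43)c12 | intermediate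
18 | (S)-5,8-dihydroxy-4-(4-hydroxy-8-methoxynaphthalen-1-yl)-3,4-dihydronaphthalen-1(2H)-one | COc1cccc2c(O)ccc([C@@H]3CCC(=O)c4c(O)ccc(O)c43)c12 | target

**Total steps:** 10. **Longest linear sequence:** 9 (steps 1–3 and 5–10).

**Steps most likely to fail**

**Step 7.**
- What may go wrong:
  - Acrolein may polymerise.
  - Acrolein may deactivate the carbene by conjugate addition.
  - β-Protonation of the homoenolate may divert material into the [4+2] manifold.
  - Facial selectivity at the methide carbon may be poor because the enal has no β-substituent to organise the transition state.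
- The fallback sets out from 10, returns at 15, and keeps C4 as the methide carbon. It replaces carbene catalysis by hydrogen-bond/base catalysis with a two-carbon nucleophile, followed by homologation.
- Methide 12 is released from 10 with aqueous NaHCO3 in toluene in the presence of a quinine- or quinidine-derived squaramide, the pseudo-enantiomer being chosen for the S sense.
- It is intercepted by Meldrum's acid to give (S)-5-{[5-(benzyloxy)-2-hydroxyphenyl][4-(benzyloxy)-8-methoxynaphthalen-1-yl]methyl}-2,2-dimethyl-1,3-dioxane-4,6-dione F1.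
- Heating with catalytic p-TsOH in toluene lactonises and decarboxylates it to (S)-6-(benzyloxy)-4-[4-(benzyloxy)-8-methoxynaphthalen-1-yl]chroman-2-one F2.
- KOH and BnBr, as in step 8, give (S)-3-[2,5-bis(benzyloxy)phenyl]-3-[4-(benzyloxy)-8-methoxynaphthalen-1-yl]propanoic acid F3.
- Arndt–Eistert homologation follows. Oxalyl chloride gives (S)-3-[2,5-bis(benzyloxy)phenyl]-3-[4-(benzyloxy)-8-methoxynaphthalen-1-yl]propanoyl chloride F4.
- Diazomethane gives (S)-4-[2,5-bis(benzyloxy)phenyl]-4-[4-(benzyloxy)-8-methoxynaphthalen-1-yl]-1-diazobutan-2-one F5.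
- Silver benzoate and Et3N in aqueous THF (Wolff rearrangement, in which the stereocentre is not the migrating carbon) deliver 15.

**Step 9.**
- What may go wrong: ring closure onto naphthalene C2′ may compete, and acid may strip benzyl groups with C-benzylation of the electron-rich rings.
- The fallback sets out from 13, returns at 18, and reverses the order of events so that no benzyl group is present and the lactone itself is the acyl donor.
- Hydrogenolysis (H2, Pd/C, EtOAc) gives (S)-7-hydroxy-5-(4-hydroxy-8-methoxynaphthalen-1-yl)-4,5-dihydro-1-benzoxepin-2(3H)-one F6.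
- TfOH in dilute CH2Cl2 at 0 °C should then open the aryl ester to the acylium ion and transfer C1 to C8a, now ortho to a small and strongly activating free hydroxyl.
- This is the Fries-type lactone-to-hydroxyketone rearrangement known for dihydrocoumarins going to 4-hydroxyindan-1-ones. Acid-induced ionisation at C4, with erosion of the configuration, would have to be watched.

**Step 6.**
- What may go wrong:
  - The very electron-rich sulfone may ionise reversibly during isolation.
  - The methide may self-condense under the acidic conditions.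
  - The peri methoxy group may participate at the cation.
- The fallback sets out from 9, returns at 12, and avoids acid altogether by using a fluoride-triggered precursor.
- Selective silylation of the phenol (TBSCl, imidazole, CH2Cl2) gives rac-[5-(benzyloxy)-2-(tert-butyldimethylsilyloxy)phenyl][4-(benzyloxy)-8-methoxynaphthalen-1-yl]methanol F7.
- Acetylation (Ac2O, Et3N, DMAP, 0 °C) gives rac-[5-(benzyloxy)-2-(tert-butyldimethylsilyloxy)phenyl][4-(benzyloxy)-8-methoxynaphthalen-1-yl]methyl acetate F8.
- In the annulation flask of step 7, CsF with 18-crown-6 replaces the stoichiometric carbonate. Desilylation is followed by 1,4-elimination of acetate and releases 12.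

**Further compounds**
F1 | step 7 | (S)-5-{[5-(benzyloxy)-2-hydroxyphenyl][4-(benzyloxy)-8-methoxynaphthalen-1-yl]methyl}-2,2-dimethyl-1,3-dioxane-4,6-dione | COc1cccc2c(OCc3ccccc3)ccc([C@H](C3C(=O)OC(C)(C)OC3=O)c3cc(OCc4ccccc4)ccc3O)c12
F2 | step 7 | (S)-6-(benzyloxy)-4-[4-(benzyloxy)-8-methoxynaphthalen-1-yl]chroman-2-one | COc1cccc2c(OCc3ccccc3)ccc([C@@H]3CC(=O)Oc4ccc(OCc5ccccc5)cc43)c12
F3 | step 7 | (S)-3-[2,5-bis(benzyloxy)phenyl]-3-[4-(benzyloxy)-8-methoxynaphthalen-1-yl]propanoic acid | COc1cccc2c(OCc3ccccc3)ccc([C@H](CC(=O)O)c3cc(OCc4ccccc4)ccc3OCc3ccccc3)c12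
F4 | step 7 | (S)-3-[2,5-bis(benzyloxy)phenyl]-3-[4-(benzyloxy)-8-methoxynaphthalen-1-yl]propanoyl chloride | COc1cccc2c(OCc3ccccc3)ccc([C@H](CC(=O)Cl)c3cc(OCc4ccccc4)ccc3OCc3ccccc3)c12
F5 | step 7 | (S)-4-[2,5-bis(benzyloxy)phenyl]-4-[4-(benzyloxy)-8-methoxynaphthalen-1-yl]-1-diazobutan-2-one | COc1cccc2c(OCc3ccccc3)ccc([C@H](CC(=O)C=[N+]=[N-])c3cc(OCc4ccccc4)ccc3OCc3ccccc3)c12
F6 | step 9 | (S)-7-hydroxy-5-(4-hydroxy-8-methoxynaphthalen-1-yl)-4,5-dihydro-1-benzoxepin-2(3H)-one | COc1cccc2c(O)ccc([C@@H]3CCC(=O)Oc4ccc(O)cc43)c12
F7 | step 6 | rac-[5-(benzyloxy)-2-(tert-butyldimethylsilyloxy)phenyl][4-(benzyloxy)-8-methoxynaphthalen-1-yl]methanol | COc1cccc2c(OCc3ccccc3)ccc(C(O)c3cc(OCc4ccccc4)ccc3O[Si](C)(C)C(C)(C)C)c12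
F8 | step 6 | rac-[5-(benzyloxy)-2-(tert-butyldimethylsilyloxy)phenyl][4-(benzyloxy)-8-methoxynaphthalen-1-yl]methyl acetate | COc1cccc2c(OCc3ccccc3)ccc(C(OC(C)=O)c3cc(OCc4ccccc4)ccc3O[Si](C)(C)C(C)(C)C)c12
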